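The trimethylcyclohexene (ring A: C1 carries the side chain, C2 the vinylic methyl, C3–C5 are CH2, C6 is CMe2) is closed at C2–C3. With C1 masked as a ketone, the quaternary C6 leaves C2 as the only enolisable carbon, so one pot turns acyclic 7-chloro-4,4-dimethylheptan-3-one into the ring A enol triflate: enolate C-alkylation closes the ring, re-enolisation and O-triflation fix the C1=C2 alkene. Negishi coupling, carboalumination–iodination and a final Heck reaction with an (R)-2-vinylchroman acid, made by enantioselective Wacker-type cyclisation, complete the target.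

Key step: step 3

Remark: the sense of induction in step 8 is assigned by analogy with related alkenylphenols, so (R,R)-Bn-BOXAX stands for the ligand antipode that delivers the (R)-chroman; this binaphthyl bis(4-benzyloxazoline) ligand is a catalyst component prepared apart from the route, and diene 18 is used as the commercial E/Z mixture.

Step 1
Reactants: 1 isobutyronitrile (2-methylpropanenitrile); 2 1-bromo-3-chloropropane
Product: 4 5-chloro-2,2-dimethylpentanenitrile, via lithiated isobutyronitrile 3 (not isolated)
Conditions: LiN(iPr)2, THF, −78 °C; then 2, −78 °C → rt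
Reagents that add atoms: none
Why: SN2 alkylation of the tertiary α-cyano carbanion should take place at the C–Br end of the dihalide because bromide is the far better leaving group, which builds the quaternary C6 and keeps the chloride for the ring closure; no stereocentre is formed.

Step 2
Reactants: 4 5-chloro-2,2-dimethylpentanenitrile
Product: 6 7-chloro-4,4-dimethylheptan-3-one, via N-lithio ketimine 5 (not isolated)
Conditions: EtLi, Et2O, −78 → 0 °C; then cold 2 M HCl, rt
Reagents that add atoms: ethyllithium (CC[Li]); water (O)
Why: Organolithium addition to a nitrile without α-hydrogen should stop at the N-lithio ketimine, and imine hydrolysis in acid (which keeps nitrogen protonated and away from the chloride) gives the ethyl ketone; no stereocentre is formed.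

Step 3
Reactants: 6 7-chloro-4,4-dimethylheptan-3-one
Product: 10 2,6,6-trimethylcyclohex-1-en-1-yl trifluoromethanesulfonate, via acyclic potassium enolate 7 (not isolated), via 2,2,6-trimethylcyclohexanone 8 (not isolated), via cyclic potassium enolate 9 (not isolated)
Conditions: KN(SiMe3)2 (1.1 equiv), THF (0.05 M), −78 → 45 °C; then KN(SiMe3)2 (1.2 equiv), −78 → 0 °C; PhNTf2, 0 °C → rt
Reagents that add atoms: N-phenylbis(trifluoromethanesulfonimide) (O=S(=O)(N(c1ccccc1)S(=O)(=O)C(F)(F)F)C(F)(F)F)
Why: The base can enolise 6 only toward C2 because C6 is quaternary, and enolate 7 displaces the primary chloride at C3 by intramolecular SN2 C-alkylation, which forms the C2–C3 bond and gives ketone 8. The closest known reaction type is the intramolecular alkylation of a ketone enolate by an ω-halide, telescoped here with standard enol triflate formation by N-phenyltriflimide. The six-membered ring closes in the 6-(enolendo)-exo-tet mode, in which the enolate carbon can reach the backside of the C–Cl bond, and the gem-dimethyl group at C6 should speed the closure. The only new stereocentre, C2 of 8, forms racemic and is erased when the second equivalent of base gives enolate 9, whose O-triflation fixes the tetrasubstituted C1=C2 double bond. The step needs C- over O-alkylation and intra- over intermolecular reaction: the potassium enolate as a tight ion pair in THF without polar additives and moderate dilution should secure both, and the blocked C6 makes both enolisations regiochemically unambiguous.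

Step 4
Reactants: 10 2,6,6-trimethylcyclohex-1-en-1-yl trifluoromethanesulfonate; 11 (4-bromobut-1-yn-1-yl)trimethylsilane
Product: 13 trimethyl[4-(2,6,6-trimethylcyclohex-1-en-1-yl)but-1-yn-1-yl]silane, via alkylzinc bromide 12 (not isolated)
Conditions: 11, Zn dust, I2 (cat.), DMA, 70 °C; then 10, PdCl2(dppf) (5 mol %), THF/DMA, 60 °C
Reagents that add atoms: none
Why: Negishi cross-coupling: zinc insertion gives the primary alkylzinc bromide, which should transmetalate to the alkenylpalladium species formed from the hindered enol triflate, the wide-bite-angle dppf ligand favouring reductive elimination over β-hydride elimination; no stereocentre is formed.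

Step 5
Reactants: 13 trimethyl[4-(2,6,6-trimethylcyclohex-1-en-1-yl)but-1-yn-1-yl]silane
Product: 14 2-(but-3-yn-1-yl)-1,3,3-trimethylcyclohex-1-ene
Conditions: K2CO3, MeOH, rt
Reagents that add atoms: none
Why: Base-catalysed methanolysis of the alkynyl C–Si bond (protodesilylation) should free the terminal alkyne and leave the tetrasubstituted ring alkene untouched.

Step 6
Reactants: 14 2-(but-3-yn-1-yl)-1,3,3-trimethylcyclohex-1-ene
Product: 16 2-[(3E)-4-iodo-3-methylbut-3-en-1-yl]-1,3,3-trimethylcyclohex-1-ene, via alkenylalane 15 (not isolated)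
Conditions: Me3Al, Cp2ZrCl2 (0.25 equiv), CH2Cl2, 0 °C → rt; then I2, THF, −30 → 0 °C
Reagents that add atoms: trimethylaluminium (C[Al](C)C); iodine (II)
Why: Zirconium-catalysed carboalumination (Negishi methylalumination) adds Me and Al syn across the terminal alkyne with Al on the terminal carbon, and iodinolysis of the C–Al bond with retention should give the (E)-trisubstituted vinyl iodide, so the geometry of the C(Me)=CH double bond of the target is set here.

Step 7
Reactants: 17 4-bromo-2-iodophenol; 18 3-methylpenta-1,3-diene (E/Z mixture)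
Product: 20 4-bromo-2-(3-methylpent-3-en-1-yl)phenol (E/Z mixture), via B-alkyl-9-BBN 19 (not isolated)
Conditions: 18, 9-BBN, THF, 0 °C → rt; then 17, PdCl2(dppf) (3 mol %), aq. K3PO4, DMF, 50 °C
Reagents that add atoms: none
Why: 9-BBN should hydroborate only the monosubstituted vinyl terminus of the diene (anti-Markovnikov), and the B-alkyl Suzuki–Miyaura coupling takes place at the C–I bond, which undergoes oxidative addition much faster than C–Br; the alkene geometry is immaterial because the alkene is consumed in step 8.

Step 8
Reactants: 20 4-bromo-2-(3-methylpent-3-en-1-yl)phenol (E/Z mixture)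
Product: 21 (2R)-6-bromo-2-ethenyl-2-methyl-3,4-dihydro-2H-chromene
Conditions: Pd(OCOCF3)2 (10 mol %), (R,R)-Bn-BOXAX (20 mol %), p-benzoquinone, MeOH, rt → 60 °C
Reagents that add atoms: none
Why: Enantioselective Wacker-type oxidative cyclisation: the phenol oxygen adds to the alkene bound to the chiral divalent palladium–bis(oxazoline) complex in a 6-exo closure at the methyl-bearing carbon, β-hydride elimination toward the terminal methyl gives the vinyl group, benzoquinone reoxidises zerovalent palladium, and the ligand, which selects the alkene face in the oxypalladation, should set the C2 stereocentre as (R).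

Step 9
Reactants: 21 (2R)-6-bromo-2-ethenyl-2-methyl-3,4-dihydro-2H-chromene
Product: 23 (2R)-2-ethenyl-2-methyl-3,4-dihydro-2H-chromene-6-carboxylic acid, via aryllithium 22 (not isolated)
Conditions: t-BuLi (2.1 equiv), THF, −78 °C; CO2; then 1 M HCl
Reagents that add atoms: carbon dioxide (O=C=O)
Why: Bromine–lithium exchange at −78 °C should be much faster than any addition to the vinyl group, and carboxylation of the aryllithium installs the acid at C6; the quaternary stereocentre is not involved.

Step 10
Reactants: 16 2-[(3E)-4-iodo-3-methylbut-3-en-1-yl]-1,3,3-trimethylcyclohex-1-ene; 23 (2R)-2-ethenyl-2-methyl-3,4-dihydro-2H-chromene-6-carboxylic acid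
Product: 24 (2R)-2-methyl-2-[(1E,3E)-4-methyl-6-(2,6,6-trimethylcyclohex-1-en-1-yl)hexa-1,3-dien-1-yl]-3,4-dihydro-2H-chromene-6-carboxylic acid (CNP0265961.1)
Conditions: Pd(OAc)2 (10 mol %), K2CO3, Bu4NCl, DMF, 50 °C; then dilute HCl
Reagents that add atoms: none
Why: Mizoroki–Heck reaction under phosphine-free conditions: the alkenylpalladium species from 16 should add to the terminal carbon of the vinyl group (which behaves like 2-methylbut-3-en-2-ol, with no β-hydrogen on the quaternary side), syn β-hydride elimination gives the (E)-disubstituted double bond, the (E)-geometry of the iodide is retained, and the stereocentre is untouched.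

Compound list
1 | isobutyronitrile (2-methylpropanenitrile) | CC(C)C#N | starting material
2 | 1-bromo-3-chloropropane | ClCCCBr | starting material
3 | 2-lithio-2-methylpropanenitrile (lithiated isobutyronitrile) | CC(C)([Li])C#N | intermediate
4 | 5-chloro-2,2-dimethylpentanenitrile | CC(C)(CCCCl)C#N | intermediate
5 | lithium (7-chloro-4,4-dimethylheptan-3-ylidene)azanide (N-lithio ketimine) | CCC(=N[Li])C(C)(C)CCCCl | intermediate
6 | 7-chloro-4,4-dimethylheptan-3-one | CCC(=O)C(C)(C)CCCCl | intermediate
7 | potassium (Z)-7-chloro-4,4-dimethylhept-2-en-3-olate | C/C=C(\[O-])C(C)(C)CCCCl.[K+] | intermediate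
8 | 2,2,6-trimethylcyclohexan-1-one (racemic) | CC1CCCC(C)(C)C1=O | intermediate
9 | potassium 2,6,6-trimethylcyclohex-1-en-1-olate | CC1=C([O-])C(C)(C)CCC1.[K+] | intermediate
10 | 2,6,6-trimethylcyclohex-1-en-1-yl trifluoromethanesulfonate | CC1=C(OS(=O)(=O)C(F)(F)F)C(C)(C)CCC1 | intermediate
11 | (4-bromobut-1-yn-1-yl)trimethylsilane | C[Si](C)(C)C#CCCBr | starting material
12 | [4-(trimethylsilyl)but-3-yn-1-yl]zinc bromide | C[Si](C)(C)C#CCC[Zn]Br | intermediate
13 | trimethyl[4-(2,6,6-trimethylcyclohex-1-en-1-yl)but-1-yn-1-yl]silane | CC1=C(CCC#C[Si](C)(C)C)C(C)(C)CCC1 | intermediate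
14 | 2-(but-3-yn-1-yl)-1,3,3-trimethylcyclohex-1-ene | CC1=C(CCC#C)C(C)(C)CCC1 | intermediate
15 | dimethyl[(1E)-2-methyl-4-(2,6,6-trimethylcyclohex-1-en-1-yl)but-1-en-1-yl]alumane | CC1=C(CC/C(C)=C/[Al](C)C)C(C)(C)CCC1 | intermediate
16 | 2-[(3E)-4-iodo-3-methylbut-3-en-1-yl]-1,3,3-trimethylcyclohex-1-ene | CC1=C(CC/C(C)=C/I)C(C)(C)CCC1 | intermediate
17 | 4-bromo-2-iodophenol | Oc1ccc(Br)cc1I | starting material
18 | 3-methylpenta-1,3-diene (E/Z mixture) | C=CC(C)=CC | starting material
19 | 9-(3-methylpent-3-en-1-yl)-9-borabicyclo[3.3.1]nonane (E/Z mixture) | CC=C(C)CCB1C2CCCC1CCC2 | intermediate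
20 | 4-bromo-2-(3-methylpent-3-en-1-yl)phenol (E/Z mixture) | CC=C(C)CCc1cc(Br)ccc1O | intermediate
21 | (2R)-6-bromo-2-ethenyl-2-methyl-3,4-dihydro-2H-chromene | C=C[C@@]1(C)CCc2cc(Br)ccc2O1 | intermediate
22 | [(2R)-2-ethenyl-2-methyl-3,4-dihydro-2H-chromen-6-yl]lithium | C=C[C@@]1(C)CCc2cc([Li])ccc2O1 | intermediate
23 | (2R)-2-ethenyl-2-methyl-3,4-dihydro-2H-chromene-6-carboxylic acid | C=C[C@@]1(C)CCc2cc(C(=O)O)ccc2O1 | intermediate
24 | (2R)-2-methyl-2-[(1E,3E)-4-methyl-6-(2,6,6-trimethylcyclohex-1-en-1-yl)hexa-1,3-dien-1-yl]-3,4-dihydro-2H-chromene-6-carboxylic acid | CC1=C(CC/C(C)=C/C=C/[C@@]2(C)CCc3cc(C(=O)O)ccc3O2)C(C)(C)CCC1 | target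

Total step count: 10. Longest linear sequence: 7 steps (steps 1 to 6, then step 10).

Steps most likely to fail

Step 3. The enolate may alkylate on oxygen to a cyclic enol ether or react between molecules, and the second enolisation of the hindered ketone may stay incomplete so that triflation stalls. The fallback sets out from 1 and comes back at 10, and makes the C2–C3 bond by ring-closing metathesis instead. Lithiated 1 (compound 3) is alkylated with 4-bromobut-1-ene to 2,2-dimethylhex-5-enenitrile F1. Addition of prop-1-en-2-yllithium gives lithium (2,4,4-trimethylocta-1,7-dien-3-ylidene)azanide F2, which aqueous HCl hydrolyses to 2,4,4-trimethylocta-1,7-dien-3-one F3. Second-generation Grubbs catalyst in CH2Cl2 at 40 °C should close F3 to 2,6,6-trimethylcyclohex-2-en-1-one F4 with loss of ethene. Conjugate reduction with Li[HB(sBu)3] in THF at −78 °C gives lithium 2,6,6-trimethylcyclohex-1-en-1-olate F5, which is trapped with N-phenyltriflimide to give 10.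

Step 8. Enantioface discrimination may be weak, with the E and Z isomers of 20 reacting with different selectivity, and oxypalladation of the electron-poor bromophenol may be slow. The fallback sets out from 20 and comes back at 21. Cyclisation of 20 without chiral ligand [Pd(OCOCF3)2, pyridine, O2, toluene, 80 °C] should give racemic 6-bromo-2-ethenyl-2-methyl-3,4-dihydro-2H-chromene F6. Its enantiomers are separated by preparative chromatography on a chiral stationary phase, and the (R)-enantiomer is 21.

Step 10. β-Aryloxy elimination, or re-ionisation of the tertiary allylic aryl ether by zerovalent palladium, may open the chroman ring or erode the configuration, and palladium hydride re-addition may scramble the diene geometry. The fallback sets out from 23 and comes back at 24. Cross-metathesis of 23 with vinylboronic acid pinacol ester (second-generation Hoveyda–Grubbs catalyst, CH2Cl2, 40 °C) should give (2R)-2-methyl-2-[(E)-2-(4,4,5,5-tetramethyl-1,3,2-dioxaborolan-2-yl)ethenyl]-3,4-dihydro-2H-chromene-6-carboxylic acid F7. Suzuki–Miyaura coupling of F7 with 16 [Pd(PPh3)4, aqueous NaOH, THF, rt] joins the two alkenyl partners with both geometries already fixed, and acidification gives 24.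

Further compounds
F1 | step 3 | 2,2-dimethylhex-5-enenitrile | C=CCCC(C)(C)C#N
F2 | step 3 | lithium (2,4,4-trimethylocta-1,7-dien-3-ylidene)azanide | C=CCCC(C)(C)C(=N[Li])C(C)=C
F3 | step 3 | 2,4,4-trimethylocta-1,7-dien-3-one | C=CCCC(C)(C)C(=O)C(C)=C
F4 | step 3 | 2,6,6-trimethylcyclohex-2-en-1-one | CC1=CCCC(C)(C)C1=O
F5 | step 3 | lithium 2,6,6-trimethylcyclohex-1-en-1-olate | CC1=C([O-])C(C)(C)CCC1.[Li+]
F6 | step 8 | racemic 6-bromo-2-ethenyl-2-methyl-3,4-dihydro-2H-chromene | C=CC1(C)CCc2cc(Br)ccc2O1
F7 | step 10 | (2R)-2-methyl-2-[(E)-2-(4,4,5,5-tetramethyl-1,3,2-dioxaborolan-2-yl)ethenyl]-3,4-dihydro-2H-chromene-6-carboxylic acid | CC1(C)OB(/C=C/[C@@]2(C)CCc3cc(C(=O)O)ccc3O2)OC1(C)C
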